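## Structural features

The target is a linear pentamer of benzene rings A to E joined only by four diaryl ether oxygens. It carries thirteen free phenolic hydroxyls and has neither a stereocentre nor a configurationally stable axis. Rings A, B, C and E are 1,2,3,5-tetraoxygenated and ring D is pentaoxygenated, so every ring is very electron-rich and the free polyphenol is prone to air oxidation (quinones) and to attack by electrophiles such as benzyl cations or Lewis acids. The real difficulty is that each ether oxygen is bonded on one side to a carbon flanked by two oxygen-bearing carbons (C4 of ring A, C2 of ring B, C4 of ring C, C6 of ring D), where copper- or palladium-mediated C–O coupling is at its weakest, while thirteen nearly equivalent hydroxyls must be told apart. Ring C is the hinge: its ether carbons C1 (oxygen to ring B) and C4 (oxygen to ring D) are para, the hydroxyls at C3 and C5 flank C4, and C2 and C6 carry hydrogen. That pattern results when a vinylketene supplying C2–C5 is annulated with an alkynyl ether supplying C6 and C1, so both crowded oxygens of ring C can be installed beforehand by O-alkylation at an sp3 carbon (ring D side) and O-alkynylation (ring B side). Atom-by-atom mapping of cyclobutenone 34, ynol ether 16 and annulation product 39 onto ring C showed no constitutional fault in this plan. The C3 oxygen of the cyclobutenone is carried as a benzyl ether and not as a silyl ether, because benzyloxyethyne is made by the same chemistry as 16, the resulting vinylogous ester is hydrolytically robust, and the end-game shrinks to one hydrogenolysis.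

## Logic of the disconnections

40 to 39. The twelve O–CH2 bonds of the benzyl ethers are cut. The free polyphenol is too oxidisable and too polar to be carried, and benzyl is the one mask that leaves under neutral, reducing conditions. Every earlier intermediate becomes a lipophilic polyether. The forward hydrogenolysis must be complete at twelve sites without touching the four diaryl ether bonds.

39 to 34 and 16. Bonds C1–C2 and C5–C6 of ring C are cut; C4–C5 is the bond that breaks and re-forms in the forward cascade. This cut removes both crowded ether carbons of ring C from the bonds to be made by coupling, because C4–O already exists in 34 at an sp3 carbon and C1–O already exists in 16 at an sp carbon. A five-ring problem becomes two two-ring problems of similar size. The forward annulation must be regioselective and both partners must survive 80–110 °C.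

34 to 26 and 31. Bonds C1–C2 and C3–C4 of the four-membered ring are cut (retro-(2+2) into a ketene and an alkynyl ether). This cycloaddition gives only the 4-aryloxy-3-alkoxy isomer, which O-alkylation of a cyclobutane-1,3-dione would not. The ring D–E unit is reduced to a carboxylic acid. Ketene 33 must be generated from 32 under non-acidic conditions and trapped faster than it dimerises.

31 to 27 and 12. The O–C(sp) bond is cut and the triple bond is traced back to two C–Cl bonds. Alkoxides add to the chloroalkyne formed in situ from 12, and the adduct is converted into the terminal ynol ether in the same flask. Two commodity chemicals remain. The forward product must be kept cold.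

26 to 24 and 25. The O–CH2 bond is cut. This sp3 O-alkylation stands in for an arylation at ring C C4 that would be very difficult. It leaves phenol 24 with a single free hydroxyl. The demand on the forward step is small, since the phenoxide has only one ortho substituent.

24 to 22. The ring D C1–O bond is traced back to a C1–CHO bond (Dakin retron). The formyl group is needed one step earlier as activating group for the ether synthesis and sits exactly where the free hydroxyl must appear. No differentiation among the ring D oxygens is then needed. Aryl, not hydride, must migrate in the peracid adduct.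

22 to 20 and 21. The ring D C6–O bond is cut. The ring E side of this ether is unhindered, so ring E can be the nucleophile, and the twice-flanked ring D carbon is activated by its ortho formyl group. Both monomers come from one aldehyde. The forward step is a copper-mediated coupling at a di-ortho-substituted C–Br bond.

20 and 21 to 18, and 18 to 17. In 20 a C–O bond is traced to C–CHO, in 21 the C–Br bond is cut, and in 18 three O–CH2 bonds are cut. One commercial aldehyde serves both halves of the D–E dimer. The bromination must stop at one bromine and must not release acid.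

16 to 13, and 13 to 11 and 12. In 16 the triple bond is traced to the two C–Cl bonds of 13, and in 13 the O–C(sp2) bond is cut. The ring B C2 oxygen, flanked twice, is thereby bonded to a small linear electrophile and not to an arene. This leaves phenol 11 with one free hydroxyl. The organolithium step must spare five benzyl ethers and the terminal ynol ether must be handled cold and acid-free.

11 to 9, and 9 to 8 and 4. The ring B C2–O bond is traced to C2–CHO (Dakin retron) and the ring A–O–ring B bond is cut at ring B C1. Ring B C1 has only one ortho neighbour and that neighbour is the activating formyl group, so the crowded ring A oxygen can be the nucleophile. Two monomers result. The coupling must accept a phenoxide with two ortho substituents.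

8 to 6 to 5, and 4 to 2 to 1. C–O is traced to C–CHO in 8, O–CH2 bonds are cut in 6 and 2, and the C–CHO bond is cut in 4. The sequence ends at three commercial polyphenols. The only selectivity issue is the site of formylation of 2.

## Other disconnections considered

Alternative 1: The cut lies inside ring D (its C1–C2 bond); the ring is assembled from a squaric ester four-carbon unit and a 1-alkoxyvinyl two-carbon unit. Ring E is attached first as an aryloxide by addition–elimination on the squaric ester, so the crowded ring D C6–O bond is made at a vinylogous ester carbon. In the forward sense the 4-alkenyl-4-alkoxycyclobutenone precursor would open (4π) to a dienylketene and close (6π) to phenol A1, whose single free hydroxyl is the ring D C1 oxygen.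
- In its favour: the ring expansion is intramolecular and a thoroughly established reaction type, the pentaoxygenated ring emerges fully differentiated, and no copper coupling at a di-ortho-substituted carbon is needed. On precedent and on reliability of the ring-forming event it is the better of the two.
- Against it here: A1 is only a ring D–E dimer, functionally the same as 24, so the two hardest ethers (at ring C C4 and ring B C2) stay unsolved. The ring D oxygens arrive as methyl and ethyl ethers, which would force a boron trihalide dealkylation of the sensitive polyphenol unless benzyl analogues of the squaric ester and of the vinyl anion can be used. The regiochemistry of the organolithium addition rests only on the difference between an aryloxy and an alkoxy vinylogous ester.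
- Comparison: structurally the alternative builds the most oxygenated ring but at the periphery of the problem, while the chosen step fuses two dimers. Mechanistically both use a 4π/6π cascade through a ketene. In step economy it would replace steps 9 to 13 by a sequence of about equal length, so it is an equal, not a shorter, way to the D–E half.

Alternative 2: The cut goes through ring A (C2–C3 and C5–C6), which is built last on the ring B oxygen. The ring B–C–D–E phenol would be O-alkylated with a halomalonate and the aryloxymalonate condensed twice (Claisen, then Dieckmann-type closure) with an acetonedicarboxylate diester under NaH in hot toluene to give trihydroxyisophthalate A2.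
- In its favour: the crowded ring A C4–O bond is made by SN2 at an sp3 carbon, and the condensation is classical phloroglucinol chemistry with cheap reagents. The benzyl esters would fall in the final hydrogenolysis with easy decarboxylation, so the end-game is as short as in the chosen plan. For the ring A–B bond itself it is the better method than the copper coupling of step 5, which must cope with a di-ortho-substituted phenoxide.
- Against it here: the plan is linear and needs the tetramer phenol first, so the ethers at ring B C2 and ring C C4 must still be made by other means, and the least certain step would be run last on the most valuable material. Aryloxymalonates are prone to retro-Claisen cleavage and self-condensation, and the polycarbonyl product can deacylate under the basic conditions.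
- Comparison: structurally it attacks a terminal ring and leaves ring C untouched. Mechanistically it is an ionic condensation that avoids ketenes and sensitive ynol ethers, which is an advantage. In step economy it is less convergent (4 + 1 instead of 2 + 2 around a new ring) and its longest linear sequence would be clearly longer.

Alternative 3: The cut goes through ring E (C2–C3 and C5–C6), grown last on the ring D C6 oxygen. The ring A–B–C–D phenol would be converted into a 2-aryloxy-3-(dimethylamino)acrolein, a three-carbon bis-electrophile, which condenses twice with a 1,3-dialkoxyacetone enolate (KOt-Bu) and aromatises by loss of dimethylamine and water to phenol A3 with a free ring E C4 hydroxyl.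
- In its favour: the di-ortho-substituted ring D C6–O bond is again formed at an sp3 carbon, ring E appears symmetrically with no regiochemical question, and A3 needs only one hydrogenolysis, the same end-game as the chosen plan.
- Against it here: the aminoacrolein is normally made by Vilsmeier-type double formylation, and the chloroiminium reagent would also attack the unsubstituted, strongly activated positions of rings A, B and C in the tetramer. The dialkoxyacetone enolate can eliminate alkoxide or self-condense. Above all the plan is linear and spends its key step on the ring D–E ether, the one that the ortho-formyl-assisted copper coupling of step 12 suits best because the ring E side is unhindered.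
- Comparison: structurally the chosen plan puts its ring construction at ring C, where both ether carbons are hard to reach by coupling. Mechanistically the alternative is a stepwise ionic (3+3) ring synthesis that tolerates no free electron-rich arene at the formylation stage. In step economy it is about equal to steps 9 to 13 for the terminal ring but less convergent overall.

Key step: step 17

Assumption: 5-bromobenzene-1,3-diol, 2,4,6-trihydroxybenzaldehyde and 3,4,5-trihydroxybenzaldehyde are taken as commercial entry points in place of the parent polyphenols, because each already carries the halogen or formyl handle that the route needs.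

Abbreviations in the step lines: AB-aryloxy = 2,4-bis(benzyloxy)-6-[2,4,6-tris(benzyloxy)phenoxy]phenoxy; DE-aryloxy = 3,4,5-tris(benzyloxy)-2-[3,4,5-tris(benzyloxy)phenoxy]phenoxy. Full names are in the compound list.

## Steps

Step 1
Reactants: 1 5-bromobenzene-1,3-diol
Product: 2 1,3-bis(benzyloxy)-5-bromobenzene
Conditions: BnBr, K2CO3, DMF, 60 °C
Reagents that add atoms: benzyl bromide, BrCc1ccccc1
Why: Williamson ether synthesis; both phenoxides are alkylated by SN2 on benzyl bromide, and the bromine-bearing ring is not nucleophilic enough for C-benzylation to compete.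

Step 2
Reactants: 2 1,3-bis(benzyloxy)-5-bromobenzene
Product: 4 2,4-bis(benzyloxy)-6-bromobenzaldehyde, via iminium chloride 3 (not isolated)
Conditions: POCl3, DMF, 0 to 80 °C; aq. NaOAc
Reagents that add atoms: N,N-dimethylformamide, CN(C)C=O; water, O
Why: Vilsmeier–Haack formylation; the chloroiminium ion should attack the position para to one benzyloxy group and ortho to the other, the site between the two benzyloxy groups being the more crowded, and hydrolysis of 3 gives the aldehyde. Any 4-bromo-2,6-bis(benzyloxy) isomer should be removable by crystallisation.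

Step 3
Reactants: 5 2,4,6-trihydroxybenzaldehyde
Product: 6 2,4,6-tris(benzyloxy)benzaldehyde
Conditions: BnBr, K2CO3, DMF, 70 °C
Reagents that add atoms: benzyl bromide, BrCc1ccccc1
Why: Williamson ether synthesis; the formyl group lowers ring nucleophilicity and so suppresses C-benzylation, and the hydrogen-bonded ortho hydroxyls are alkylated last at the higher temperature.

Step 4
Reactants: 6 2,4,6-tris(benzyloxy)benzaldehyde
Product: 8 2,4,6-tris(benzyloxy)phenol, via aryl formate 7 (not isolated)
Conditions: mCPBA, CH2Cl2, 0 °C to rt; K2CO3 (cat.), MeOH, 0 °C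
Reagents that add atoms: 3-chloroperbenzoic acid, OOC(=O)c1cccc(Cl)c1
Why: Dakin-type Baeyer–Villiger oxidation; the 2,4,6-trialkoxyphenyl group migrates far faster than hydrogen in the Criegee adduct, and mild methanolysis of 7 frees the phenol. One equivalent of peracid at low temperature should protect the electron-rich product from over-oxidation.

Step 5
Reactants: 8 2,4,6-tris(benzyloxy)phenol; 4 2,4-bis(benzyloxy)-6-bromobenzaldehyde
Product: 9 2,4-bis(benzyloxy)-6-[2,4,6-tris(benzyloxy)phenoxy]benzaldehyde
Conditions: CuI (cat.), picolinic acid (cat.), K3PO4, DMSO, 90 °C, Ar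
Reagents that add atoms: none
Why: Ullmann diaryl ether synthesis; the CuI–picolinic acid system accepts phenoxides with two ortho substituents and the ortho formyl group activates the C–Br bond of 4. The ether is formed at ring B C1, whose only ortho neighbour on the electrophile is that formyl group.

Step 6
Reactants: 9 2,4-bis(benzyloxy)-6-[2,4,6-tris(benzyloxy)phenoxy]benzaldehyde
Product: 11 2,4-bis(benzyloxy)-6-[2,4,6-tris(benzyloxy)phenoxy]phenol, via aryl formate 10 (not isolated)
Conditions: mCPBA, CH2Cl2, 0 °C to rt; K2CO3 (cat.), MeOH, 0 °C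
Reagents that add atoms: 3-chloroperbenzoic acid, OOC(=O)c1cccc(Cl)c1
Why: Dakin-type Baeyer–Villiger oxidation; the formyl carbon sits on a ring with two ortho and one para oxygen donor, so aryl migration should be clean. The activating group of step 5 is thereby exchanged for the ring B C2 hydroxyl, the only free hydroxyl of 11.

Step 7
Reactants: 11 2,4-bis(benzyloxy)-6-[2,4,6-tris(benzyloxy)phenoxy]phenol; 12 trichloroethylene
Product: 13 1,5-bis(benzyloxy)-2-{[(E)-1,2-dichloroethenyl]oxy}-3-[2,4,6-tris(benzyloxy)phenoxy]benzene
Conditions: K2CO3, DMF, 70 °C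
Reagents that add atoms: none
Why: Base-mediated O-vinylation; loss of HCl from 12 gives dichloroacetylene in situ, and anti addition of phenoxide and proton across it gives the (E)-1,2-dichlorovinyl ether. The electrophile is small and linear, so the two groups flanking the phenoxide oxygen should not block it.

Step 8
Reactants: 13 1,5-bis(benzyloxy)-2-{[(E)-1,2-dichloroethenyl]oxy}-3-[2,4,6-tris(benzyloxy)phenoxy]benzene
Product: 16 1,5-bis(benzyloxy)-2-(ethynyloxy)-3-[2,4,6-tris(benzyloxy)phenoxy]benzene, via chloroethynyl ether 14 (not isolated), via lithium acetylide 15 (not isolated)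
Conditions: n-BuLi, THF, –78 °C; MeOH, –78 °C
Reagents that add atoms: none
Why: Standard dichlorovinyl ether route to alkynyl ethers; dehydrochlorination gives 14, chlorine–lithium exchange gives 15, and cold protonation gives the terminal ynol ether. Benzyl aryl ethers should not be metalated at –78 °C on this time scale; 16 is purified on base-washed silica and stored cold.

Step 9
Reactants: 17 3,4,5-trihydroxybenzaldehyde
Product: 18 3,4,5-tris(benzyloxy)benzaldehyde
Conditions: BnBr, K2CO3, DMF, 70 °C
Reagents that add atoms: benzyl bromide, BrCc1ccccc1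
Why: Williamson ether synthesis on all three phenoxides; the formyl group disfavours C-alkylation.

Step 10
Reactants: 18 3,4,5-tris(benzyloxy)benzaldehyde
Product: 20 3,4,5-tris(benzyloxy)phenol, via aryl formate 19 (not isolated)
Conditions: mCPBA, CH2Cl2, 0 °C to rt; K2CO3 (cat.), MeOH, 0 °C
Reagents that add atoms: 3-chloroperbenzoic acid, OOC(=O)c1cccc(Cl)c1
Why: Dakin-type Baeyer–Villiger oxidation; the para alkoxy group supports aryl migration as in the trimethoxy series, and methanolysis of 19 gives the ring E phenol.

Step 11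
Reactants: 18 3,4,5-tris(benzyloxy)benzaldehyde
Product: 21 3,4,5-tris(benzyloxy)-2-bromobenzaldehyde
Conditions: NBS, MeCN, rt, dark
Reagents that add atoms: N-bromosuccinimide, BrN1C(=O)CCC1=O
Why: Electrophilic aromatic bromination; C2 is ortho and para to benzyloxy groups and is the only type of free ring position. NBS in a polar solvent in the dark reacts by the ionic path and releases no HBr that could cleave benzyl ethers, and the first bromine deactivates the ring against a second.

Step 12
Reactants: 20 3,4,5-tris(benzyloxy)phenol; 21 3,4,5-tris(benzyloxy)-2-bromobenzaldehyde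
Product: 22 3,4,5-tris(benzyloxy)-2-[3,4,5-tris(benzyloxy)phenoxy]benzaldehyde
Conditions: CuI (cat.), picolinic acid (cat.), K3PO4, DMSO, 100 °C, Ar
Reagents that add atoms: none
Why: Ullmann diaryl ether synthesis on an ortho-carbonyl-activated aryl bromide, the pattern used for gallate-derived diaryl ethers; the unhindered phenoxide 20 compensates for the two ortho substituents at the C–Br carbon. This sets the ring D C6–O–ring E bond.

Step 13
Reactants: 22 3,4,5-tris(benzyloxy)-2-[3,4,5-tris(benzyloxy)phenoxy]benzaldehyde
Product: 24 3,4,5-tris(benzyloxy)-2-[3,4,5-tris(benzyloxy)phenoxy]phenol, via aryl formate 23 (not isolated)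
Conditions: mCPBA, CH2Cl2, 0 °C to rt; K2CO3 (cat.), MeOH, 0 °C
Reagents that add atoms: 3-chloroperbenzoic acid, OOC(=O)c1cccc(Cl)c1
Why: Dakin-type Baeyer–Villiger oxidation; the ortho aryloxy and para benzyloxy donors favour aryl migration, and the formyl carbon becomes the ring D C1 hydroxyl, the only free hydroxyl of 24.

Step 14
Reactants: 24 3,4,5-tris(benzyloxy)-2-[3,4,5-tris(benzyloxy)phenoxy]phenol; 25 bromoacetic acid
Product: 26 (DE-aryloxy)acetic acid
Conditions: NaH, THF–DMF, 0 to 50 °C; 1 M HCl
Reagents that add atoms: none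
Why: Williamson etherification; NaH forms the phenoxide and the carboxylate, and SN2 at the CH2Br carbon makes the future ring C C4–O bond at an sp3 carbon. The reacting oxygen has only one ortho substituent.

Step 15
Reactants: 27 benzyl alcohol; 12 trichloroethylene
Product: 31 benzyloxyethyne, via dichlorovinyl ether 28 (not isolated), via chloroethynyl ether 29 (not isolated), via lithium acetylide 30 (not isolated)
Conditions: KH, THF, 0 °C to rt; n-BuLi, –78 °C; MeOH, –78 °C
Reagents that add atoms: none
Why: One-pot alkoxyacetylene synthesis; the alkoxide adds to dichloroacetylene generated from 12, and n-BuLi converts 28 by elimination and chlorine–lithium exchange into 30, which is protonated cold. The product is kept below 25 °C and used at once, because benzyl alkynyl ethers undergo (3,3)-sigmatropic rearrangement near 60 °C.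

Step 16
Reactants: 26 (DE-aryloxy)acetic acid; 31 benzyloxyethyne
Product: 34 rac-3-(benzyloxy)-4-(DE-aryloxy)cyclobut-2-en-1-one, via acid chloride 32 (not isolated), via aryloxyketene 33 (not isolated)
Conditions: (COCl)2, DMF (cat.), CH2Cl2, 0 °C to rt, evaporate; then 31 (excess), i-Pr2NEt (slow addition), CH2Cl2, 0 °C to rt
Reagents that add atoms: none
Why: Dehydrochlorination of 32 gives ketene 33, which the alkoxyacetylene traps in a (2+2) cycloaddition; the nucleophilic CH terminus bonds to the ketene carbonyl carbon and the oxygen-bearing alkyne carbon to the ketene α-carbon, so only the 3-alkoxy-4-aryloxy isomer should form. Excess 31 and slow ketene generation suppress ketene dimerisation; 34 is racemic at C4, which is of no consequence.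

Step 17
Reactants: 34 rac-3-(benzyloxy)-4-(DE-aryloxy)cyclobut-2-en-1-one; 16 1,5-bis(benzyloxy)-2-(ethynyloxy)-3-[2,4,6-tris(benzyloxy)phenoxy]benzene
Product: 39 3-(benzyloxy)-5-(AB-aryloxy)-2-(DE-aryloxy)phenol, via vinylketene 35 (not isolated), via 4-vinylcyclobutenone 36 (not isolated), via dienylketene 37 (not isolated), via cyclohexadienone 38 (not isolated)
Conditions: toluene, 80 then 110 °C, sealed tube, Ar, dark; 16 in slight excess
Reagents that add atoms: none
Why: Danheiser benzannulation of a cyclobutenone with an alkynyl ether, applied to a 3-alkoxy-4-aryloxycyclobutenone and an aryl ethynyl ether. Conrotatory 4π opening of 34, the C4 aryloxy donor rotating outward, should give (Z)-vinylketene 35, whose ketene carbonyl carbon is attacked by the nucleophilic CH terminus of 16; the (2+2) cycloaddition closes 4-vinylcyclobutenone 36. A second, reversible 4π opening gives dienylketene 37, and ring C is closed by a thermally allowed disrotatory 6π electrocyclisation between the ketene carbon and the aryloxy-bearing triene terminus, which re-forms the bond that was C1–C4 of 34; dienone 38 then tautomerises irreversibly to phenol 39. The net result is two new skeletal bonds, C1–C2 and C5–C6 of ring C, with both diaryl ether oxygens already in place. No stereocentre is created: the only one involved, C4 of racemic 34, is lost on aromatisation. The selectivity that matters is regiochemical and is secured by the polarisation of the ynol ether, whose CH carbon bonds to the ketene carbonyl carbon so that the ring B oxygen ends up para to the ring D oxygen; the two ortho substituents twist the aryl group of 16 out of conjugation and leave the oxygen lone pair to the alkyne. Outward rotation of the aryloxy group also places hydrogen, not oxygen, on the inside of the triene terminus, which eases the 6π closure. Since 16 has no β-hydrogen it cannot lose ketene by retro-ene fragmentation at 110 °C, and because the opening of 34 is reversible the cyclobutenone acts as a reservoir that keeps the vinylketene concentration low.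

Step 18
Reactants: 39 3-(benzyloxy)-5-(AB-aryloxy)-2-(DE-aryloxy)phenol
Product: 40 5-[2,4-dihydroxy-6-(2,4,6-trihydroxyphenoxy)phenoxy]-2-[3,4,5-trihydroxy-2-(3,4,5-trihydroxyphenoxy)phenoxy]benzene-1,3-diol
Conditions: H2 (1 atm), Pd/C (10% Pd on carbon), THF–MeOH, rt; filtration under Ar
Reagents that add atoms: none
Why: Hydrogenolysis of twelve benzyl aryl ethers; diaryl ethers are inert, the only by-product is toluene, and the neutral reducing medium protects the polyphenol from oxidation.

## Compound list

1 | 5-bromobenzene-1,3-diol | Oc1cc(O)cc(Br)c1 | starting material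
2 | 1,3-bis(benzyloxy)-5-bromobenzene | Brc1cc(OCc9ccccc9)cc(OCc9ccccc9)c1 | intermediate
3 | {[2,4-bis(benzyloxy)-6-bromophenyl]methylidene}dimethylammonium chloride | C[N+](C)=Cc1c(Br)cc(OCc9ccccc9)cc1OCc9ccccc9.[Cl-] | intermediate
4 | 2,4-bis(benzyloxy)-6-bromobenzaldehyde | O=Cc1c(Br)cc(OCc9ccccc9)cc1OCc9ccccc9 | intermediate
5 | 2,4,6-trihydroxybenzaldehyde | O=Cc1c(O)cc(O)cc1O | starting material
6 | 2,4,6-tris(benzyloxy)benzaldehyde | O=Cc1c(OCc9ccccc9)cc(OCc9ccccc9)cc1OCc9ccccc9 | intermediate
7 | 2,4,6-tris(benzyloxy)phenyl formate | O=COc1c(OCc9ccccc9)cc(OCc9ccccc9)cc1OCc9ccccc9 | intermediate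
8 | 2,4,6-tris(benzyloxy)phenol | Oc1c(OCc9ccccc9)cc(OCc9ccccc9)cc1OCc9ccccc9 | intermediate
9 | 2,4-bis(benzyloxy)-6-[2,4,6-tris(benzyloxy)phenoxy]benzaldehyde | O=Cc2c(Oc3c(OCc9ccccc9)cc(OCc9ccccc9)cc3OCc9ccccc9)cc(OCc9ccccc9)cc2OCc9ccccc9 | intermediate
10 | 2,4-bis(benzyloxy)-6-[2,4,6-tris(benzyloxy)phenoxy]phenyl formate | O=COc2c(Oc3c(OCc9ccccc9)cc(OCc9ccccc9)cc3OCc9ccccc9)cc(OCc9ccccc9)cc2OCc9ccccc9 | intermediate
11 | 2,4-bis(benzyloxy)-6-[2,4,6-tris(benzyloxy)phenoxy]phenol | Oc2c(Oc3c(OCc9ccccc9)cc(OCc9ccccc9)cc3OCc9ccccc9)cc(OCc9ccccc9)cc2OCc9ccccc9 | intermediate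
12 | trichloroethylene | ClC=C(Cl)Cl | starting material
13 | 1,5-bis(benzyloxy)-2-{[(E)-1,2-dichloroethenyl]oxy}-3-[2,4,6-tris(benzyloxy)phenoxy]benzene | Cl/C=C(/Cl)Oc2c(Oc3c(OCc9ccccc9)cc(OCc9ccccc9)cc3OCc9ccccc9)cc(OCc9ccccc9)cc2OCc9ccccc9 | intermediate
14 | 1,5-bis(benzyloxy)-2-[(chloroethynyl)oxy]-3-[2,4,6-tris(benzyloxy)phenoxy]benzene | ClC#COc2c(Oc3c(OCc9ccccc9)cc(OCc9ccccc9)cc3OCc9ccccc9)cc(OCc9ccccc9)cc2OCc9ccccc9 | intermediate
15 | lithium {2,4-bis(benzyloxy)-6-[2,4,6-tris(benzyloxy)phenoxy]phenoxy}acetylide | [Li]C#COc2c(Oc3c(OCc9ccccc9)cc(OCc9ccccc9)cc3OCc9ccccc9)cc(OCc9ccccc9)cc2OCc9ccccc9 | intermediate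
16 | 1,5-bis(benzyloxy)-2-(ethynyloxy)-3-[2,4,6-tris(benzyloxy)phenoxy]benzene | C#COc2c(Oc3c(OCc9ccccc9)cc(OCc9ccccc9)cc3OCc9ccccc9)cc(OCc9ccccc9)cc2OCc9ccccc9 | intermediate
17 | 3,4,5-trihydroxybenzaldehyde | O=Cc1cc(O)c(O)c(O)c1 | starting material
18 | 3,4,5-tris(benzyloxy)benzaldehyde | O=Cc1cc(OCc9ccccc9)c(OCc9ccccc9)c(OCc9ccccc9)c1 | intermediate
19 | 3,4,5-tris(benzyloxy)phenyl formate | O=COc1cc(OCc9ccccc9)c(OCc9ccccc9)c(OCc9ccccc9)c1 | intermediate
20 | 3,4,5-tris(benzyloxy)phenol | Oc1cc(OCc9ccccc9)c(OCc9ccccc9)c(OCc9ccccc9)c1 | intermediate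
21 | 3,4,5-tris(benzyloxy)-2-bromobenzaldehyde | O=Cc1cc(OCc9ccccc9)c(OCc9ccccc9)c(OCc9ccccc9)c1Br | intermediate
22 | 3,4,5-tris(benzyloxy)-2-[3,4,5-tris(benzyloxy)phenoxy]benzaldehyde | O=Cc4cc(OCc9ccccc9)c(OCc9ccccc9)c(OCc9ccccc9)c4Oc5cc(OCc9ccccc9)c(OCc9ccccc9)c(OCc9ccccc9)c5 | intermediate
23 | 3,4,5-tris(benzyloxy)-2-[3,4,5-tris(benzyloxy)phenoxy]phenyl formate | O=COc4cc(OCc9ccccc9)c(OCc9ccccc9)c(OCc9ccccc9)c4Oc5cc(OCc9ccccc9)c(OCc9ccccc9)c(OCc9ccccc9)c5 | intermediate
24 | 3,4,5-tris(benzyloxy)-2-[3,4,5-tris(benzyloxy)phenoxy]phenol | Oc4cc(OCc9ccccc9)c(OCc9ccccc9)c(OCc9ccccc9)c4Oc5cc(OCc9ccccc9)c(OCc9ccccc9)c(OCc9ccccc9)c5 | intermediate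
25 | bromoacetic acid | OC(=O)CBr | starting material
26 | {3,4,5-tris(benzyloxy)-2-[3,4,5-tris(benzyloxy)phenoxy]phenoxy}acetic acid | OC(=O)COc4cc(OCc9ccccc9)c(OCc9ccccc9)c(OCc9ccccc9)c4Oc5cc(OCc9ccccc9)c(OCc9ccccc9)c(OCc9ccccc9)c5 | intermediate
27 | benzyl alcohol | OCc1ccccc1 | starting material
28 | benzyl (E)-1,2-dichloroethenyl ether | Cl/C=C(/Cl)OCc1ccccc1 | intermediate
29 | benzyl chloroethynyl ether | ClC#COCc1ccccc1 | intermediate
30 | lithium (benzyloxy)acetylide | [Li]C#COCc1ccccc1 | intermediate
31 | benzyloxyethyne, [(ethynyloxy)methyl]benzene | C#COCc1ccccc1 | intermediate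
32 | {3,4,5-tris(benzyloxy)-2-[3,4,5-tris(benzyloxy)phenoxy]phenoxy}acetyl chloride | ClC(=O)COc4cc(OCc9ccccc9)c(OCc9ccccc9)c(OCc9ccccc9)c4Oc5cc(OCc9ccccc9)c(OCc9ccccc9)c(OCc9ccccc9)c5 | intermediate
33 | 2-{3,4,5-tris(benzyloxy)-2-[3,4,5-tris(benzyloxy)phenoxy]phenoxy}ethen-1-one (aryloxyketene) | O=C=COc4cc(OCc9ccccc9)c(OCc9ccccc9)c(OCc9ccccc9)c4Oc5cc(OCc9ccccc9)c(OCc9ccccc9)c(OCc9ccccc9)c5 | intermediate
34 | rac-3-(benzyloxy)-4-{3,4,5-tris(benzyloxy)-2-[3,4,5-tris(benzyloxy)phenoxy]phenoxy}cyclobut-2-en-1-one | O=C1C=C(OCc9ccccc9)C1Oc4cc(OCc9ccccc9)c(OCc9ccccc9)c(OCc9ccccc9)c4Oc5cc(OCc9ccccc9)c(OCc9ccccc9)c(OCc9ccccc9)c5 | intermediate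
35 | (3Z)-3-(benzyloxy)-4-{3,4,5-tris(benzyloxy)-2-[3,4,5-tris(benzyloxy)phenoxy]phenoxy}buta-1,3-dien-1-one | O=C=C/C(OCc9ccccc9)=C/Oc4cc(OCc9ccccc9)c(OCc9ccccc9)c(OCc9ccccc9)c4Oc5cc(OCc9ccccc9)c(OCc9ccccc9)c(OCc9ccccc9)c5 | intermediate
36 | rac-3-{2,4-bis(benzyloxy)-6-[2,4,6-tris(benzyloxy)phenoxy]phenoxy}-4-[(Z)-1-(benzyloxy)-2-{3,4,5-tris(benzyloxy)-2-[3,4,5-tris(benzyloxy)phenoxy]phenoxy}ethenyl]cyclobut-2-en-1-one | O=C1C=C(Oc2c(Oc3c(OCc9ccccc9)cc(OCc9ccccc9)cc3OCc9ccccc9)cc(OCc9ccccc9)cc2OCc9ccccc9)C1/C(OCc9ccccc9)=C/Oc4cc(OCc9ccccc9)c(OCc9ccccc9)c(OCc9ccccc9)c4Oc5cc(OCc9ccccc9)c(OCc9ccccc9)c(OCc9ccccc9)c5 | intermediate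
37 | (3E,5Z)-5-(benzyloxy)-3-{2,4-bis(benzyloxy)-6-[2,4,6-tris(benzyloxy)phenoxy]phenoxy}-6-{3,4,5-tris(benzyloxy)-2-[3,4,5-tris(benzyloxy)phenoxy]phenoxy}hexa-1,3,5-trien-1-one | O=C=C/C(Oc2c(Oc3c(OCc9ccccc9)cc(OCc9ccccc9)cc3OCc9ccccc9)cc(OCc9ccccc9)cc2OCc9ccccc9)=C\C(OCc9ccccc9)=C\Oc4cc(OCc9ccccc9)c(OCc9ccccc9)c(OCc9ccccc9)c4Oc5cc(OCc9ccccc9)c(OCc9ccccc9)c(OCc9ccccc9)c5 | intermediate
38 | rac-5-(benzyloxy)-3-{2,4-bis(benzyloxy)-6-[2,4,6-tris(benzyloxy)phenoxy]phenoxy}-6-{3,4,5-tris(benzyloxy)-2-[3,4,5-tris(benzyloxy)phenoxy]phenoxy}cyclohexa-2,4-dien-1-one | O=C1C=C(Oc2c(Oc3c(OCc9ccccc9)cc(OCc9ccccc9)cc3OCc9ccccc9)cc(OCc9ccccc9)cc2OCc9ccccc9)C=C(OCc9ccccc9)C1Oc4cc(OCc9ccccc9)c(OCc9ccccc9)c(OCc9ccccc9)c4Oc5cc(OCc9ccccc9)c(OCc9ccccc9)c(OCc9ccccc9)c5 | intermediate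
39 | 3-(benzyloxy)-5-{2,4-bis(benzyloxy)-6-[2,4,6-tris(benzyloxy)phenoxy]phenoxy}-2-{3,4,5-tris(benzyloxy)-2-[3,4,5-tris(benzyloxy)phenoxy]phenoxy}phenol | Oc1cc(Oc2c(Oc3c(OCc9ccccc9)cc(OCc9ccccc9)cc3OCc9ccccc9)cc(OCc9ccccc9)cc2OCc9ccccc9)cc(OCc9ccccc9)c1Oc4cc(OCc9ccccc9)c(OCc9ccccc9)c(OCc9ccccc9)c4Oc5cc(OCc9ccccc9)c(OCc9ccccc9)c(OCc9ccccc9)c5 | intermediate
40 | 5-[2,4-dihydroxy-6-(2,4,6-trihydroxyphenoxy)phenoxy]-2-[3,4,5-trihydroxy-2-(3,4,5-trihydroxyphenoxy)phenoxy]benzene-1,3-diol | Oc1cc(O)c(Oc2cc(O)cc(O)c2Oc2cc(O)c(Oc3cc(O)c(O)c(O)c3Oc3cc(O)c(O)c(O)c3)c(O)c2)c(O)c1 | target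

## Step count and least certain steps

Total: 18 steps. Longest linear sequence: 8 steps (3, 4, 5, 6, 7, 8, 17, 18; the ring D–E branch 9, 11, 12, 13, 14, 16, 17, 18 is equally long).

**Step 17 (key step).** The (2+2) capture of vinylketene 35 by 16 may be slower than dimerisation of the ketene or its acylation of phenol already formed, because both partners are electron-rich. The vinylogous ester stabilisation of 34 may also push the first ring opening to temperatures at which 16 oligomerises. The fallback sets out from 24 and 11 and returns at 40. It takes ring C from a preformed benzene ring whose two formyl groups activate the central carbon for substitution and later become the two hydroxyls. Commercial 5-bromo-2-fluoro-1,3-dimethylbenzene is brominated at both methyl groups (NBS, dibenzoyl peroxide, PhCF3, reflux) to 5-bromo-1,3-bis(dibromomethyl)-2-fluorobenzene F1 and hydrolysed (AgNO3, aqueous EtOH) to 5-bromo-2-fluorobenzene-1,3-dicarbaldehyde F2. The phenoxide of 24 displaces the doubly ortho-activated fluoride (SNAr; K2CO3, DMF, rt) to give 5-bromo-2-(DE-aryloxy)benzene-1,3-dicarbaldehyde F3. Ullmann coupling of its unhindered C–Br bond with 11 (CuI, picolinic acid, K3PO4, DMSO, 90 °C) gives 5-(AB-aryloxy)-2-(DE-aryloxy)benzene-1,3-dicarbaldehyde F4. Twofold Baeyer–Villiger oxidation and methanolysis (mCPBA; K2CO3, MeOH) gives 5-(AB-aryloxy)-2-(DE-aryloxy)benzene-1,3-diol F5, which is hydrogenolysed over Pd/C to 40.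

**Step 15.** The benzyl ynol ether may be lost by (3,3)-sigmatropic rearrangement to an arylketene during isolation, or acetylide 30 may undergo benzylic metalation and Wittig rearrangement if the lithiation warms. The fallback sets out from 26 and returns at 40. Commercial ethoxyethyne, which is stable at room temperature, replaces 31 in step 16 and should give 3-ethoxy-4-(DE-aryloxy)cyclobut-2-en-1-one F6. Benzannulation with 16 as in step 17 gives 3-ethoxy-5-(AB-aryloxy)-2-(DE-aryloxy)phenol F7. Hydrogenolysis gives the ring C monoethyl ether of the target F8, and the remaining aryl ethyl ether is cleaved with BBr3 (CH2Cl2, –78 °C to rt, MeOH quench) to 40. The price is one more step and a Lewis-acid dealkylation at the end.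

**Step 7.** O-Vinylation of the doubly flanked phenoxide of 11 may be slow, with build-up of hazardous dichloroacetylene and oxidative loss of the electron-rich phenoxide on long heating in DMF. The fallback sets out from 10 and returns at 16 through 14 and 15. The methanolysis of step 6 is omitted and formate 10 is isolated. Dichloromethylenation of its formyl group (PPh3, CCl4, THF, 60 °C; the Ramirez-type olefination that turns formates and formamides into ynol ether and ynamide precursors) gives 1,5-bis(benzyloxy)-2-[(2,2-dichloroethenyl)oxy]-3-[2,4,6-tris(benzyloxy)phenoxy]benzene F11. n-BuLi at –78 °C converts F11 by elimination and chlorine–lithium exchange into 14 and 15, and cold protonation gives 16.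

**Step 5.** Coupling may be slow because the nucleophilic oxygen of 8 is flanked by two benzyloxy groups; protodebromination of 4, aldehyde degradation in basic DMSO and oxidation of the phenoxide then compete. The fallback sets out from 8 and returns at 9, using copper-free nucleophilic aromatic substitution on the fluoro analogue of 4. Commercial 1,3,5-trifluorobenzene is treated with two equivalents of sodium benzyloxide (NaH, BnOH, NMP, 100 °C) to give 1,3-bis(benzyloxy)-5-fluorobenzene F9. Vilsmeier–Haack formylation as in step 2 gives 2,4-bis(benzyloxy)-6-fluorobenzaldehyde F10. The phenoxide of 8 then displaces the ortho-formyl-activated fluoride (Cs2CO3, DMF, 100 °C) to give 9.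

## Further compounds

F1 | step 17 | 5-bromo-1,3-bis(dibromomethyl)-2-fluorobenzene | BrC(Br)c1cc(Br)cc(C(Br)Br)c1F
F2 | step 17 | 5-bromo-2-fluorobenzene-1,3-dicarbaldehyde | O=Cc1cc(Br)cc(C=O)c1F
F3 | step 17 | 5-bromo-2-{3,4,5-tris(benzyloxy)-2-[3,4,5-tris(benzyloxy)phenoxy]phenoxy}benzene-1,3-dicarbaldehyde | O=Cc1cc(Br)cc(C=O)c1Oc4cc(OCc9ccccc9)c(OCc9ccccc9)c(OCc9ccccc9)c4Oc5cc(OCc9ccccc9)c(OCc9ccccc9)c(OCc9ccccc9)c5
F4 | step 17 | 5-{2,4-bis(benzyloxy)-6-[2,4,6-tris(benzyloxy)phenoxy]phenoxy}-2-{3,4,5-tris(benzyloxy)-2-[3,4,5-tris(benzyloxy)phenoxy]phenoxy}benzene-1,3-dicarbaldehyde | O=Cc1cc(Oc2c(Oc3c(OCc9ccccc9)cc(OCc9ccccc9)cc3OCc9ccccc9)cc(OCc9ccccc9)cc2OCc9ccccc9)cc(C=O)c1Oc4cc(OCc9ccccc9)c(OCc9ccccc9)c(OCc9ccccc9)c4Oc5cc(OCc9ccccc9)c(OCc9ccccc9)c(OCc9ccccc9)c5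
F5 | step 17 | 5-{2,4-bis(benzyloxy)-6-[2,4,6-tris(benzyloxy)phenoxy]phenoxy}-2-{3,4,5-tris(benzyloxy)-2-[3,4,5-tris(benzyloxy)phenoxy]phenoxy}benzene-1,3-diol | Oc1cc(Oc2c(Oc3c(OCc9ccccc9)cc(OCc9ccccc9)cc3OCc9ccccc9)cc(OCc9ccccc9)cc2OCc9ccccc9)cc(O)c1Oc4cc(OCc9ccccc9)c(OCc9ccccc9)c(OCc9ccccc9)c4Oc5cc(OCc9ccccc9)c(OCc9ccccc9)c(OCc9ccccc9)c5
F6 | step 15 | rac-3-ethoxy-4-{3,4,5-tris(benzyloxy)-2-[3,4,5-tris(benzyloxy)phenoxy]phenoxy}cyclobut-2-en-1-one | CCOC1=CC(=O)C1Oc4cc(OCc9ccccc9)c(OCc9ccccc9)c(OCc9ccccc9)c4Oc5cc(OCc9ccccc9)c(OCc9ccccc9)c(OCc9ccccc9)c5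
F7 | step 15 | 3-ethoxy-5-{2,4-bis(benzyloxy)-6-[2,4,6-tris(benzyloxy)phenoxy]phenoxy}-2-{3,4,5-tris(benzyloxy)-2-[3,4,5-tris(benzyloxy)phenoxy]phenoxy}phenol | CCOc1cc(Oc2c(Oc3c(OCc9ccccc9)cc(OCc9ccccc9)cc3OCc9ccccc9)cc(OCc9ccccc9)cc2OCc9ccccc9)cc(O)c1Oc4cc(OCc9ccccc9)c(OCc9ccccc9)c(OCc9ccccc9)c4Oc5cc(OCc9ccccc9)c(OCc9ccccc9)c(OCc9ccccc9)c5
F8 | step 15 | 3-ethoxy-5-[2,4-dihydroxy-6-(2,4,6-trihydroxyphenoxy)phenoxy]-2-[3,4,5-trihydroxy-2-(3,4,5-trihydroxyphenoxy)phenoxy]phenol | CCOc1cc(Oc2c(Oc3c(O)cc(O)cc3O)cc(O)cc2O)cc(O)c1Oc4cc(O)c(O)c(O)c4Oc5cc(O)c(O)c(O)c5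
F9 | step 5 | 1,3-bis(benzyloxy)-5-fluorobenzene | Fc1cc(OCc9ccccc9)cc(OCc9ccccc9)c1
F10 | step 5 | 2,4-bis(benzyloxy)-6-fluorobenzaldehyde | O=Cc1c(F)cc(OCc9ccccc9)cc1OCc9ccccc9
F11 | step 7 | 1,5-bis(benzyloxy)-2-[(2,2-dichloroethenyl)oxy]-3-[2,4,6-tris(benzyloxy)phenoxy]benzene | ClC(Cl)=COc2c(Oc3c(OCc9ccccc9)cc(OCc9ccccc9)cc3OCc9ccccc9)cc(OCc9ccccc9)cc2OCc9ccccc9
A1 | alternative 1 | 5-ethoxy-3,4-dimethoxy-2-(3,4,5-trimethoxyphenoxy)phenol | Oc1cc(OCC)c(OC)c(OC)c1Oc1cc(OC)c(OC)c(OC)c1
A2 | alternative 2 | dibenzyl 5-[3,5-bis(benzyloxy)-2-(3,5-bis(benzyloxy)-4-{3,4,5-tris(benzyloxy)-2-[3,4,5-tris(benzyloxy)phenoxy]phenoxy}phenoxy)phenoxy]-2,4,6-trihydroxybenzene-1,3-dicarboxylate | O=C(OCc9ccccc9)c1c(O)c(Oc2cc(OCc9ccccc9)cc(OCc9ccccc9)c2Oc3cc(OCc9ccccc9)c(Oc4cc(OCc9ccccc9)c(OCc9ccccc9)c(OCc9ccccc9)c4Oc5cc(OCc9ccccc9)c(OCc9ccccc9)c(OCc9ccccc9)c5)c(OCc9ccccc9)c3)c(O)c(C(=O)OCc9ccccc9)c1O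
A3 | alternative 3 | 2,6-bis(benzyloxy)-4-{2,3,4-tris(benzyloxy)-6-[2,6-bis(benzyloxy)-4-{2,4-bis(benzyloxy)-6-[2,4,6-tris(benzyloxy)phenoxy]phenoxy}phenoxy]phenoxy}phenol | Oc5c(OCc9ccccc9)cc(Oc4c(OCc9ccccc9)c(OCc9ccccc9)c(OCc9ccccc9)cc4Oc3c(OCc9ccccc9)cc(Oc2c(Oc1c(OCc9ccccc9)cc(OCc9ccccc9)cc1OCc9ccccc9)cc(OCc9ccccc9)cc2OCc9ccccc9)cc3OCc9ccccc9)cc5OCc9ccccc9
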